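## Structural features

The target is a flavone: benzo ring A is fused through the C4a–C8a bond to the 4-pyranone ring C, and phenyl ring B is attached to C2 by one C2–C1' bond. Ring A bears oxygen at C5 (OH, hydrogen-bonded to the C4 carbonyl), C6 (OMe), C7 (OH) and C8a (ring oxygen O1), with hydrogen only at C8. Ring C has a methoxy group at C3, and ring B has a 4'-OH flanked by two 3-methylbut-2-enyl (prenyl) groups at C3' and C5'. There is no stereocentre and no stereogenic double bond, so no stereocentres stand next to each other and nothing has to be set or relayed. The fragile parts are the two trisubstituted prenyl alkenes ortho to a phenol (protic and strong Lewis acids close chromans or add HX, peracids and dioxiranes epoxidise, hydrogenation saturates), the electron-rich ring A, and on the way the cyclobutenone, the siloxyalkyne and the aryl silyl ethers. The real difficulty is differentiation: four ring A oxygens in three states with the methyl ether at C6 between the two free hydroxyls, plus the C3 methoxy group and two linear prenyl groups that must survive the ring C chemistry. The key step uses the sequence C8a(O)–C8(H)–C7(O)–C6(O)–C5(O)–C4a(H): a 2,3-dimethoxycyclobutenone supplies C8a, C6, C5 and C4a, a siloxyalkyne supplies C8 and C7, and the new bonds C8a–C8, C7–C6 and C8a–C4a deliver O1 as free OH, O7 as silyl ether and O6/O5 as methyl ethers, of which O5 later lies peri to C4=O and can be unmasked alone.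

## Logic of the disconnections

31 ⇒ 30. In the forward sense the bonds broken are the two O–Si bonds at O7 and O4'. This keeps the ortho-prenylphenol and the 7-hydroxyl masked to the end, so no earlier step sees a free phenol beside a prenyl group. The demand is that both silyl ethers survive steps 9 to 12 and leave together under buffered fluoride.

30 ⇒ 29. The O5–CH3 bond. O5 is the only ether oxygen that shares a six-membered chelate with the C4 carbonyl, so O5 and O6 can both travel as methyl ethers without an extra protecting group. The forward step must cleave one of three methyl ethers without protic acid.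

29 ⇒ 28 ⇒ 25. The O3–CH3 bond, then the C3–O bond. Removing the C3 oxygen turns ring C into a plain flavone that can be made from an alkyne, and C3–H is the only acidic sp2 C–H of 25. The forward steps need an oxidation that leaves the prenyl alkenes alone and a methylation without nucleophilic base.

25 ⇒ 14 + 21 + 22. Three ring C bonds are cut: C4a–C4, C4–C3 and O1–C2. The molecule falls into a ring A half, a ring B half with both prenyl groups, and one carbon, which is the most convergent cut available. The demand is iodine on the ring A carbon between OH and OMe, insertion of 22 before alkyne coupling, and six-membered closure.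

14 ⇒ 13. The C–I bond at the future C4a. This reduces the ring A half to the phenol that the benzannulation delivers. The forward iodination must choose between two positions ortho to the hydroxyl and relies on the bulk of the silyl ether.

13 ⇒ 3 + 8. C8a–C8, C7–C6 and C8a–C4a are cut. All of ring A falls into a four-carbon and a two-carbon piece, and the four oxygens come out differentiated without a protecting-group step. The forward cascade needs a regioselective (2+2) union and an alkyne that survives 80 °C.

3 ⇒ 2 ⇒ 1. The two C4–H bonds are traced back to C4–O and C4=O. 1 already holds the four-membered ring and both methoxy groups, so two redox steps suffice. The demands are a single hydride addition to 1 and deoxygenation of 2 at C4 without loss of methanol or allylic transposition.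

8 ⇒ 4 + 5. The C–O and O–Si bonds; the two carbons come from 4, the oxygen from a peroxide, the silicon from 5. The demands are O- rather than C-silylation of 7 and careful handling of a sensitive ynol ether.

21 ⇒ 20 ⇒ 17 + 18. The O–Si bond, then the C(aryl)–C(sp) bond. This is a standard cross-coupling; the terminal alkyne must be freed without harming the prenyl groups.

17 ⇒ 15 + 16. Both C(aryl)–CH2 bonds. The iodine of 15 blocks the para position during C-alkylation and then serves as the coupling handle, so ring B needs no functional-group interconversion. The demand is C- over O-alkylation and linear (SN2) attachment.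

## Other disconnections considered

Alternative 1: The cut is at the CH2–CH bond of each prenyl group, leading back to the 3',5'-bis(hydroxymethyl) flavone A2 and 2-methylprop-1-enylboronic acid A3.
- **Forward step:** under a diaryl hydrogen phosphate catalyst each 2-hydroxybenzyl alcohol unit of A2 would lose water to an ortho-quinone methide, and the alkenyl group of A3 would add to the exocyclic methylene to give the 5,7-bis(methoxymethyl) ether A1. No ring is formed.
- **In favour:** the linear prenyl regiochemistry is built in, and the alkenes arrive last, so C3 oxidation and peri-demethylation could be run on alkene-free material. On this point the alternative is the better of the two plans.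
- **Against:** the 4'-phenol is conjugated to the C4 carbonyl and is a poor quinone methide precursor. Two such events are needed on one ring. After the first, an ortho-prenylphenol sits in a Brønsted acid medium, which invites chroman closure. The acetal groups on ring A are also acid-labile, as is their final removal beside the prenyl groups.
- **Structure:** the alternative solves ring B and leaves the ring A oxygen pattern to a separate synthesis; the chosen plan solves ring A and carries ring B through.
- **Mechanism:** an ionic conjugate addition to a transient intermediate stands against a thermal pericyclic cascade whose regiochemistry is set by polarisation.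
- **Step economy:** one deprotection follows A1, but ring A must still be made and differentiated beforehand, so the total is not expected to be lower.

Alternative 2: The cut is the C4a–C5 bond, leading back to the pyranone β-keto ester A5.
- **Forward step:** base would turn the side chain on C8a into an extended enolate whose C4a carbon attacks the ester carbon (an intramolecular Claisen condensation), closing ring A to the 4'-O-allyl ether A4.
- **In favour:** the 5-OH comes from the ester carbonyl, the 7-OH from the ketone and the 6-OMe from the α-methoxy group, so ring A appears with its final oxygen pattern and no demethylation or iodination question arises. The end game (one deallylation with zerovalent palladium) is shorter; here the alternative is the better plan.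
- **Against:** the most acidic proton of A5 lies between ketone and ester, and its removal makes the ester part of a stabilised enolate. Closure then needs a polyanion with carbon nucleophilicity at C4a, and O-acylation, retro-Claisen cleavage and pyranone opening compete. A5 itself requires a 2-aryl-3-methoxy-4-pyranone and a lateral acylation, several uncertain steps with the prenyl groups on board.
- **Structure:** both plans close ring A at C4a as the key event; the chosen one forms three bonds from two small pieces, the alternative one bond from a linear chain.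
- **Mechanism:** pericyclic regiocontrol stands against enolate chemoselectivity.
- **Step economy:** equal or better after the key step, worse before it.

Alternative 3: The cut removes C3 (bonds C3–C2 and C3–C4), leading back to the 2-aryl-3-silyloxybenzofuran A7 and 3-chloro-3-methoxydiazirine A8.
- **Forward step:** loss of nitrogen from A8 would give chloro(methoxy)carbene A9, which would cyclopropanate the enol ether bond of A7; opening of the cyclopropane with loss of chloride would expand the furan into ring C and give A6.
- **In favour:** C3 and its methoxy group arrive in one operation, which is better than the two steps (hydroxylation, methylation) of the chosen plan, and no carbon monoxide or palladium is needed.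
- **Against:** A9 is a donor-stabilised carbene of low electrophilicity, and the double bond it must attack is part of an aromatic benzofuran, so fragmentation or dimerisation of the carbene would be expected to compete. A8 is a hazardous reagent. After A6, two prenyl groups must be put on a hindered dibromide with linear selectivity and three acetals removed by acid beside them.
- **Structure:** the alternative addresses ring C only; ring A must be pre-made and differentiated as in the chosen plan, so the two are equal on that point.
- **Mechanism:** a carbene cycloaddition and ring expansion of thin precedent stands against a benzannulation type with close precedent.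
- **Step economy:** fewer steps after the key event (two against nine), more before it, so the totals are similar.

Key step: step 4

Remark: the target is achiral; 2 and 10 are racemic and their stereocentres are destroyed in later events.
Remark: ring B is built from 4-iodophenol, whose iodine blocks the para position during C-prenylation and then serves as the alkyne handle.
Remark: atom map of the key step: C1, C2, C3, C4 of 3 become C8a, C6, C5, C4a; the CH and C–O carbons of 8 become C8 and C7.

## Steps

Step 1
Reactants: 1 dimethyl squarate
Product: 2 4-hydroxy-2,3-dimethoxycyclobut-2-en-1-one (racemic)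
Conditions: LiAlH(OtBu)3, THF, −78 → −20 °C; aq potassium sodium tartrate
Reagents that add atoms: none
Why: Mono-1,2-reduction of a cyclobutenedione: the hindered alkoxyaluminium hydride adds once to one of the two equivalent carbonyl groups and the aluminium alkoxide resists a second addition at low temperature; the new C4 stereocentre is racemic and is erased in step 2.

Step 2
Reactants: 2 4-hydroxy-2,3-dimethoxycyclobut-2-en-1-one
Product: 3 2,3-dimethoxycyclobut-2-en-1-one
Conditions: Et3SiH (5 equiv), BF3·OEt2 (0.2 equiv), CH2Cl2, −78 → −30 °C
Reagents that add atoms: none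
Why: Ionic hydrogenation: BF3 ionises the C4–OH bond to a methoxy-stabilised oxocyclobutenyl cation and Et3SiH transfers hydride to C4, the unsubstituted terminus, which restores the conjugated dimethoxy enone. Lewis-acid-mediated substitution at C4 by silicon-bound nucleophiles is established for squarate-derived 4-hydroxycyclobutenones; low temperature and excess silane are meant to outrun loss of methanol.

Step 3
Reactants: 4 acetylene; 5 triisopropylsilyl trifluoromethanesulfonate
Product: 8 (triisopropylsilyloxy)acetylene, via lithium acetylide 6 (not isolated), via lithium ethynolate 7 (not isolated)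
Conditions: n-BuLi, THF, −78 °C; t-BuOOLi (t-BuOOH + LiN(SiMe3)2), −78 → 0 °C; 5, −78 → 0 °C
Reagents that add atoms: tert-butyl hydroperoxide, CC(C)(C)OO
Why: Electrophilic oxygen transfer from lithium tert-butyl peroxide to a lithium acetylide (SN2 at the peroxide oxygen) gives the ynolate, and the hard, bulky silyl triflate silylates it on oxygen, the standard entry to 1-siloxyalkynes. The triisopropylsilyl group is what should make the ynol ether isolable.

Step 4
Reactants: 3 2,3-dimethoxycyclobut-2-en-1-one; 8 (triisopropylsilyloxy)acetylene
Product: 13 3,4-dimethoxy-5-(triisopropylsilyloxy)phenol, via vinylketene 9 (not isolated), via vinylcyclobutenone 10 (not isolated), via dienylketene 11 (not isolated), via cyclohexadienone 12 (not isolated)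
Conditions: 8 (1.5 equiv), toluene, 80 °C, sealed tube, argon
Reagents that add atoms: none
Why: Heating opens 3 by conrotatory four-electron electrocyclic cleavage of C1–C4 to vinylketene 9. The ketene C=C of 9 then adds 8 in a regioselective (2+2) cycloaddition: the electrophilic ketene carbon bonds to the nucleophilic unsubstituted alkyne carbon (C8a–C8) and the ketene α-carbon to the oxygen-bearing carbon (C6–C7), giving 10. A second four-electron opening gives dienylketene 11; the opening is reversible and the methoxy group prefers outward rotation, so the (3Z) isomer that can cyclise is the one consumed. Ring A, the only ring formed, closes by a thermal disrotatory six-electron electrocyclisation between the ketene carbon and the terminal CH2 (C8a–C4a) to 12, which tautomerises irreversibly to phenol 13. The closest known reaction type is the Danheiser benzannulation of cyclobutenones with siloxyalkynes, which gives resorcinol monosilyl ethers. No stereocentre is created, since that of 10 is lost on aromatisation. The one selectivity needed is the regiochemistry of the (2+2) step, secured by the polarisation of the siloxyalkyne (β-carbon nucleophilic) against the ketene (central carbon electrophilic); this places the silyloxy group meta and the methoxy groups para and meta to the new OH. Excess 8 should suppress acylation of 13 by 9.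

Step 5
Reactants: 13 3,4-dimethoxy-5-(triisopropylsilyloxy)phenol
Product: 14 2-iodo-3,4-dimethoxy-5-(triisopropylsilyloxy)phenol
Conditions: N-iodosuccinimide (1.0 equiv), CH2Cl2, −40 → 0 °C
Reagents that add atoms: N-iodosuccinimide, O=C1CCC(=O)N1I
Why: Electrophilic aromatic iodination ortho to the free hydroxyl: both open positions are ortho to OH, but the one beside the silyl ether is screened by the triisopropylsilyl group, so attack should occur at the carbon between OH and OMe (para to the silyloxy group). One equivalent at low temperature limits double iodination.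

Step 6
Reactants: 15 4-iodophenol; 16 prenyl bromide
Product: 17 4-iodo-2,6-bis(3-methylbut-2-en-1-yl)phenol
Conditions: 16 (2.5 equiv), aq KOH, rt
Reagents that add atoms: none
Why: ortho-C-Alkylation of an ambident phenoxide by SN2 at the CH2 end of the allylic bromide, hence linear prenyl groups: water hydrogen-bonds the phenoxide oxygen and steers alkylation to carbon, and iodine blocks the para position. Two-fold C-prenylation of 4-halophenols in water is known, though O-alkylated and mono-alkylated material must be separated off.

Step 7
Reactants: 17 4-iodo-2,6-bis(3-methylbut-2-en-1-yl)phenol; 18 trimethylsilylacetylene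
Product: 20 4-ethynyl-2,6-bis(3-methylbut-2-en-1-yl)phenol, via silylalkyne 19 (not isolated)
Conditions: PdCl2(PPh3)2 (2 mol %), CuI (4 mol %), Et3N, THF, rt; then K2CO3 (cat.), MeOH, rt
Reagents that add atoms: none
Why: Sonogashira coupling (oxidative addition of the aryl iodide to zerovalent palladium formed in situ, copper acetylide transmetalation), followed in the same flask by methanolysis of the C(sp)–Si bond; free phenols and isolated trisubstituted alkenes are tolerated.

Step 8
Reactants: 20 4-ethynyl-2,6-bis(3-methylbut-2-en-1-yl)phenol
Product: 21 tert-butyl[4-ethynyl-2,6-bis(3-methylbut-2-en-1-yl)phenoxy]dimethylsilane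
Conditions: TBSCl, imidazole, DMF, 40 °C
Reagents that add atoms: tert-butyldimethylsilyl chloride, CC(C)(C)[Si](C)(C)Cl
Why: Silylation of the phenol with imidazole-activated silyl chloride; the flanking CH2 groups slow the reaction (hence gentle warming) and make the resulting aryl silyl ether robust towards LiN(iPr)2, Et2NH and MgI2 later on.

Step 9
Reactants: 14 2-iodo-3,4-dimethoxy-5-(triisopropylsilyloxy)phenol; 21 tert-butyl[4-ethynyl-2,6-bis(3-methylbut-2-en-1-yl)phenoxy]dimethylsilane; 22 carbon monoxide
Product: 25 2-[4-(tert-butyldimethylsilyloxy)-3,5-bis(3-methylbut-2-en-1-yl)phenyl]-5,6-dimethoxy-7-(triisopropylsilyloxy)-4H-chromen-4-one, via ynone 23 (not isolated), via enaminone 24 (not isolated)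
Conditions: PdCl2(PPh3)2 (5 mol %), 22 (1 atm), Et2NH, 60 °C
Reagents that add atoms: none
Why: Carbonylative Sonogashira-type coupling and cyclisation: oxidative addition of 14 to zerovalent palladium, insertion of 22 and coupling with the terminal alkyne give ynone 23. Et2NH adds to 23 to give enaminone 24, and the ortho-hydroxyl then displaces the amine at the β-carbon, which enforces six-membered (flavone) over five-membered (aurone) closure. Carbonylative annulation of 2-iodophenols with arylacetylenes in secondary amines is a known flavone synthesis.

Step 10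
Reactants: 25 2-[4-(tert-butyldimethylsilyloxy)-3,5-bis(3-methylbut-2-en-1-yl)phenyl]-5,6-dimethoxy-7-(triisopropylsilyloxy)-4H-chromen-4-one
Product: 28 2-[4-(tert-butyldimethylsilyloxy)-3,5-bis(3-methylbut-2-en-1-yl)phenyl]-3-hydroxy-5,6-dimethoxy-7-(triisopropylsilyloxy)-4H-chromen-4-one, via 3-lithioflavone 26 (not isolated), via 3-boronate ester 27 (not isolated)
Conditions: LiN(iPr)2, THF, −78 °C; B(OMe)3, −78 → 0 °C; AcOH, 30% H2O2, 0 °C
Reagents that add atoms: hydrogen peroxide, OO
Why: Vinylic deprotonation at C3 by the lithium amide (the only acidic sp2 C–H, α to the carbonyl), boration, and oxidative 1,2-shift from boron to oxygen; this lithiation–borate–peroxide sequence is the known route from flavones to 3-hydroxyflavones. Cold H2O2 buffered by AcOH should not form peracid fast enough to epoxidise the prenyl groups.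

Step 11
Reactants: 28 2-[4-(tert-butyldimethylsilyloxy)-3,5-bis(3-methylbut-2-en-1-yl)phenyl]-3-hydroxy-5,6-dimethoxy-7-(triisopropylsilyloxy)-4H-chromen-4-one
Product: 29 2-[4-(tert-butyldimethylsilyloxy)-3,5-bis(3-methylbut-2-en-1-yl)phenyl]-3,5,6-trimethoxy-7-(triisopropylsilyloxy)-4H-chromen-4-one
Conditions: Me3SiCHN2, iPr2NEt, MeOH–MeCN, rt
Reagents that add atoms: trimethylsilyldiazomethane, C[Si](C)(C)C=[N+]=[N-]
Why: O-Methylation of the acidic enolic 3-OH by a diazomethane-type reagent with methanol as proton shuttle; no carbonate or hydroxide is present, so the aryl silyl ethers, in particular the activated one at C7, are not exposed to nucleophilic base.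

Step 12
Reactants: 29 2-[4-(tert-butyldimethylsilyloxy)-3,5-bis(3-methylbut-2-en-1-yl)phenyl]-3,5,6-trimethoxy-7-(triisopropylsilyloxy)-4H-chromen-4-one
Product: 30 2-[4-(tert-butyldimethylsilyloxy)-3,5-bis(3-methylbut-2-en-1-yl)phenyl]-5-hydroxy-3,6-dimethoxy-7-(triisopropylsilyloxy)-4H-chromen-4-one
Conditions: MgI2·OEt2 (3 equiv), toluene, 70 °C; pH 7 buffer
Reagents that add atoms: none
Why: Chelation-assisted demethylation: magnesium binds C4=O and O5 in a six-membered chelate and iodide removes the methyl group by SN2. Methoxy groups peri to a carbonyl are cleaved selectively by MgI2, the C6 and C3 ethers lack this six-membered activation, and the medium holds no protic acid that could attack the prenyl groups.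

Step 13
Reactants: 30 2-[4-(tert-butyldimethylsilyloxy)-3,5-bis(3-methylbut-2-en-1-yl)phenyl]-5-hydroxy-3,6-dimethoxy-7-(triisopropylsilyloxy)-4H-chromen-4-one
Product: 31 5,7-dihydroxy-2-[4-hydroxy-3,5-bis(3-methylbut-2-en-1-yl)phenyl]-3,6-dimethoxy-4H-chromen-4-one (target)
Conditions: Bu4NF (2.5 equiv), AcOH, THF, 0 °C
Reagents that add atoms: none
Why: Fluoride-induced cleavage of both aryl silyl ethers (Si–F bond formation); AcOH buffers the phenoxides, so the ortho-prenylphenol and the 5,7-dihydroxyflavone should be released without acid- or base-promoted side reactions.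

## Compound list

1 | dimethyl squarate | COC1=C(OC)C(=O)C1=O | starting material
2 | 4-hydroxy-2,3-dimethoxycyclobut-2-en-1-one (racemic) | COC1=C(OC)C(=O)C1O | intermediate
3 | 2,3-dimethoxycyclobut-2-en-1-one | COC1=C(OC)C(=O)C1 | intermediate
4 | acetylene | C#C | starting material
5 | triisopropylsilyl trifluoromethanesulfonate | CC(C)[Si](OS(=O)(=O)C(F)(F)F)(C(C)C)C(C)C | starting material
6 | lithium acetylide | [Li]C#C | intermediate (not isolated)
7 | lithium ethynolate | [Li]OC#C | intermediate (not isolated)
8 | (triisopropylsilyloxy)acetylene | C#CO[Si](C(C)C)(C(C)C)C(C)C | intermediate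
9 | 2,3-dimethoxybuta-1,3-dien-1-one | C=C(OC)C(OC)=C=O | intermediate (not isolated)
10 | 4-methoxy-4-(1-methoxyethenyl)-3-(triisopropylsilyloxy)cyclobut-2-en-1-one (racemic) | C=C(OC)C1(OC)C(=O)C=C1O[Si](C(C)C)(C(C)C)C(C)C | intermediate (not isolated)
11 | (3Z)-4,5-dimethoxy-3-(triisopropylsilyloxy)hexa-1,3,5-trien-1-one | O=C=C/C(O[Si](C(C)C)(C(C)C)C(C)C)=C(OC)\C(OC)=C | intermediate (not isolated)
12 | 4,5-dimethoxy-3-(triisopropylsilyloxy)cyclohexa-2,4-dien-1-one | O=C1C=C(O[Si](C(C)C)(C(C)C)C(C)C)C(OC)=C(OC)C1 | intermediate (not isolated)
13 | 3,4-dimethoxy-5-(triisopropylsilyloxy)phenol | COc1c(OC)cc(O)cc1O[Si](C(C)C)(C(C)C)C(C)C | intermediate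
14 | 2-iodo-3,4-dimethoxy-5-(triisopropylsilyloxy)phenol | COc1c(OC)c(I)c(O)cc1O[Si](C(C)C)(C(C)C)C(C)C | intermediate
15 | 4-iodophenol | Oc1ccc(I)cc1 | starting material
16 | prenyl bromide | CC(C)=CCBr | starting material
17 | 4-iodo-2,6-bis(3-methylbut-2-en-1-yl)phenol | CC(C)=CCc1cc(I)cc(CC=C(C)C)c1O | intermediate
18 | trimethylsilylacetylene | C#C[Si](C)(C)C | starting material
19 | 2,6-bis(3-methylbut-2-en-1-yl)-4-[(trimethylsilyl)ethynyl]phenol | CC(C)=CCc1cc(C#C[Si](C)(C)C)cc(CC=C(C)C)c1O | intermediate (not isolated)
20 | 4-ethynyl-2,6-bis(3-methylbut-2-en-1-yl)phenol | CC(C)=CCc1cc(C#C)cc(CC=C(C)C)c1O | intermediate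
21 | tert-butyl[4-ethynyl-2,6-bis(3-methylbut-2-en-1-yl)phenoxy]dimethylsilane | CC(C)=CCc1cc(C#C)cc(CC=C(C)C)c1O[Si](C)(C)C(C)(C)C | intermediate
22 | carbon monoxide | [C-]#[O+] | starting material
23 | 3-[4-(tert-butyldimethylsilyloxy)-3,5-bis(3-methylbut-2-en-1-yl)phenyl]-1-[2-hydroxy-5,6-dimethoxy-4-(triisopropylsilyloxy)phenyl]prop-2-yn-1-one | COc1c(OC)c(C(=O)C#Cc2cc(CC=C(C)C)c(O[Si](C)(C)C(C)(C)C)c(CC=C(C)C)c2)c(O)cc1O[Si](C(C)C)(C(C)C)C(C)C | intermediate (not isolated)
24 | 3-[4-(tert-butyldimethylsilyloxy)-3,5-bis(3-methylbut-2-en-1-yl)phenyl]-3-(diethylamino)-1-[2-hydroxy-5,6-dimethoxy-4-(triisopropylsilyloxy)phenyl]prop-2-en-1-one (alkene geometry not defined) | CCN(CC)C(=CC(=O)c1c(O)cc(O[Si](C(C)C)(C(C)C)C(C)C)c(OC)c1OC)c1cc(CC=C(C)C)c(O[Si](C)(C)C(C)(C)C)c(CC=C(C)C)c1 | intermediate (not isolated)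
25 | 2-[4-(tert-butyldimethylsilyloxy)-3,5-bis(3-methylbut-2-en-1-yl)phenyl]-5,6-dimethoxy-7-(triisopropylsilyloxy)-4H-chromen-4-one | COc1c(O[Si](C(C)C)(C(C)C)C(C)C)cc2oc(-c3cc(CC=C(C)C)c(O[Si](C)(C)C(C)(C)C)c(CC=C(C)C)c3)cc(=O)c2c1OC | intermediate
26 | 3-lithio derivative of 25 | COc1c(O[Si](C(C)C)(C(C)C)C(C)C)cc2oc(-c3cc(CC=C(C)C)c(O[Si](C)(C)C(C)(C)C)c(CC=C(C)C)c3)c([Li])c(=O)c2c1OC | intermediate (not isolated)
27 | dimethyl {2-[4-(tert-butyldimethylsilyloxy)-3,5-bis(3-methylbut-2-en-1-yl)phenyl]-5,6-dimethoxy-4-oxo-7-(triisopropylsilyloxy)-4H-chromen-3-yl}boronate | COc1c(O[Si](C(C)C)(C(C)C)C(C)C)cc2oc(-c3cc(CC=C(C)C)c(O[Si](C)(C)C(C)(C)C)c(CC=C(C)C)c3)c(B(OC)OC)c(=O)c2c1OC | intermediate (not isolated)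
28 | 2-[4-(tert-butyldimethylsilyloxy)-3,5-bis(3-methylbut-2-en-1-yl)phenyl]-3-hydroxy-5,6-dimethoxy-7-(triisopropylsilyloxy)-4H-chromen-4-one | COc1c(O[Si](C(C)C)(C(C)C)C(C)C)cc2oc(-c3cc(CC=C(C)C)c(O[Si](C)(C)C(C)(C)C)c(CC=C(C)C)c3)c(O)c(=O)c2c1OC | intermediate
29 | 2-[4-(tert-butyldimethylsilyloxy)-3,5-bis(3-methylbut-2-en-1-yl)phenyl]-3,5,6-trimethoxy-7-(triisopropylsilyloxy)-4H-chromen-4-one | COc1c(O[Si](C(C)C)(C(C)C)C(C)C)cc2oc(-c3cc(CC=C(C)C)c(O[Si](C)(C)C(C)(C)C)c(CC=C(C)C)c3)c(OC)c(=O)c2c1OC | intermediate
30 | 2-[4-(tert-butyldimethylsilyloxy)-3,5-bis(3-methylbut-2-en-1-yl)phenyl]-5-hydroxy-3,6-dimethoxy-7-(triisopropylsilyloxy)-4H-chromen-4-one | COc1c(O[Si](C(C)C)(C(C)C)C(C)C)cc2oc(-c3cc(CC=C(C)C)c(O[Si](C)(C)C(C)(C)C)c(CC=C(C)C)c3)c(OC)c(=O)c2c1O | intermediate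
31 | 5,7-dihydroxy-2-[4-hydroxy-3,5-bis(3-methylbut-2-en-1-yl)phenyl]-3,6-dimethoxy-4H-chromen-4-one | COc1c(O)cc2oc(-c3cc(CC=C(C)C)c(O)c(CC=C(C)C)c3)c(OC)c(=O)c2c1O | target

## Step count and least certain steps

Total: 13 steps. Longest linear sequence: 9 steps (1, 2, 4, 5, 9, 10, 11, 12, 13, from dimethyl squarate).

**Step 4 (key step).** The most likely failure is thermal loss of 8 before it meets 9 (migration of silicon from oxygen to carbon, or oligomerisation of the unsubstituted ynol ether), or acylation of the product phenol by the ketene. The parent siloxyalkyne has no substituent to slow these paths. Fallback (functionalising a bought arene instead of building the ring; sets out from 5 and comes back at 13): commercial 3-hydroxy-4,5-dimethoxybenzaldehyde F1 is silylated with 5 (2,6-lutidine, CH2Cl2) to 3,4-dimethoxy-5-(triisopropylsilyloxy)benzaldehyde F2. Baeyer–Villiger (Dakin-type) oxidation with mCPBA gives 3,4-dimethoxy-5-(triisopropylsilyloxy)phenyl formate F3, and brief methanolysis (NaHCO3, MeOH) releases 13.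

**Step 2.** The cation may collapse by loss of methanol (the usual acid pathway of such alcohols) before hydride transfer, or hydride may be delivered to the methoxy-bearing allyl terminus, which would erode regiocontrol. Fallback (radical instead of cationic deoxygenation; from 2 to 3): 1,1'-thiocarbonyldiimidazole converts 2 into O-(2,3-dimethoxy-4-oxocyclobut-2-en-1-yl) 1H-imidazole-1-carbothioate F4. Barton–McCombie reduction (Bu3SnH, Et3B, air, toluene, rt) then gives 3; room temperature keeps the cyclobutenone closed.

**Step 3.** The monolithium acetylide may disproportionate on warming, the small ynolate may be silylated on carbon, or the volatile, acid-sensitive product may be lost on isolation. Fallback (ynolate by cleavage of an ester dianion instead of acetylide oxidation; sets out from 5, comes back at 7): ethyl bromoacetate F5 is deprotonated with LiN(SiMe3)2 at −78 °C to lithium 2-bromo-1-ethoxyethenolate F6. Bromine–lithium exchange with t-BuLi gives lithium 1-ethoxy-2-lithioethenolate F7, which loses lithium ethoxide at 0 °C to give 7; silylation with 5 as in step 3 gives 8.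

**Step 5.** Site selectivity may be poor, because the competing ortho position is para to a methoxy group and electronically at least as activated, and the very electron-rich ring may be iodinated twice. Fallback (directed ortho-metalation instead of electrophilic substitution; from 13 to 14): MOMCl/iPr2NEt gives [2,3-dimethoxy-5-(methoxymethoxy)phenoxy]triisopropylsilane F8. n-BuLi (THF, 0 °C) removes the proton between the two cooperating ether groups, the other ortho position being blocked by the silyl ether, to give [4-lithio-2,3-dimethoxy-5-(methoxymethoxy)phenoxy]triisopropylsilane F9. Iodine gives [4-iodo-2,3-dimethoxy-5-(methoxymethoxy)phenoxy]triisopropylsilane F10, and catalytic HCl in MeOH removes the acetal to give 14.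

**Step 9.** At a hindered, electron-rich aryl iodide, oxidative addition and insertion of 22 may be slow, so direct alkyne coupling, proto-deiodination or five-membered closure may compete. Fallback (polar acylation instead of palladium carbonylation; sets out from 14 and 21, comes back at 23):
- 14 is protected (MOMCl, iPr2NEt) as iodide F10, and iodine–lithium exchange (n-BuLi, −78 °C) gives aryllithium F9.
- 21 is deprotonated (n-BuLi) and acylated with N-methoxy-N-methylcarbamoyl chloride to N-methoxy-N-methyl-3-[4-(tert-butyldimethylsilyloxy)-3,5-bis(3-methylbut-2-en-1-yl)phenyl]prop-2-ynamide F11.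
- F9 adds to F11 to give 3-[4-(tert-butyldimethylsilyloxy)-3,5-bis(3-methylbut-2-en-1-yl)phenyl]-1-[2,3-dimethoxy-6-(methoxymethoxy)-4-(triisopropylsilyloxy)phenyl]prop-2-yn-1-one F12.
- Acetal cleavage (cat. HCl, MeOH) gives 23, which Et2NH converts into 25 as in step 9.

**Step 12.** The C3 methyl ether, which can form a five-membered chelate, may be cleaved in competition, or conversion may stall at a temperature the silyl ethers tolerate. Fallback (reversed order, so that selectivity rests on O-methylation instead; from 28 to 30): 28 has only one methoxy group beside the carbonyl and is demethylated with MgI2·OEt2 to 2-[4-(tert-butyldimethylsilyloxy)-3,5-bis(3-methylbut-2-en-1-yl)phenyl]-3,5-dihydroxy-6-methoxy-7-(triisopropylsilyloxy)-4H-chromen-4-one F13. One equivalent of trimethylsilyldiazomethane then methylates only the 3-OH, the chelated 5-OH being unreactive, and gives 30.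

## Further compounds

F1 | step 4 | 3-hydroxy-4,5-dimethoxybenzaldehyde | COc1cc(C=O)cc(O)c1OC
F2 | step 4 | 3,4-dimethoxy-5-(triisopropylsilyloxy)benzaldehyde | COc1cc(C=O)cc(O[Si](C(C)C)(C(C)C)C(C)C)c1OC
F3 | step 4 | 3,4-dimethoxy-5-(triisopropylsilyloxy)phenyl formate | COc1cc(OC=O)cc(O[Si](C(C)C)(C(C)C)C(C)C)c1OC
F4 | step 2 | O-(2,3-dimethoxy-4-oxocyclobut-2-en-1-yl) 1H-imidazole-1-carbothioate | COC1=C(OC)C(=O)C1OC(=S)n1ccnc1
F5 | step 3 | ethyl bromoacetate | CCOC(=O)CBr
F6 | step 3 | lithium 2-bromo-1-ethoxyethenolate | CCOC(O[Li])=CBr
F7 | step 3 | lithium 1-ethoxy-2-lithioethenolate | CCOC(O[Li])=C[Li]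
F8 | step 5 | [2,3-dimethoxy-5-(methoxymethoxy)phenoxy]triisopropylsilane | COCOc1cc(O[Si](C(C)C)(C(C)C)C(C)C)c(OC)c(OC)c1
F9 | step 5 | [4-lithio-2,3-dimethoxy-5-(methoxymethoxy)phenoxy]triisopropylsilane | COCOc1cc(O[Si](C(C)C)(C(C)C)C(C)C)c(OC)c(OC)c1[Li]
F10 | step 5 | [4-iodo-2,3-dimethoxy-5-(methoxymethoxy)phenoxy]triisopropylsilane | COCOc1cc(O[Si](C(C)C)(C(C)C)C(C)C)c(OC)c(OC)c1I
F11 | step 9 | N-methoxy-N-methyl-3-[4-(tert-butyldimethylsilyloxy)-3,5-bis(3-methylbut-2-en-1-yl)phenyl]prop-2-ynamide | CON(C)C(=O)C#Cc1cc(CC=C(C)C)c(O[Si](C)(C)C(C)(C)C)c(CC=C(C)C)c1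
F12 | step 9 | 3-[4-(tert-butyldimethylsilyloxy)-3,5-bis(3-methylbut-2-en-1-yl)phenyl]-1-[2,3-dimethoxy-6-(methoxymethoxy)-4-(triisopropylsilyloxy)phenyl]prop-2-yn-1-one | COCOc1cc(O[Si](C(C)C)(C(C)C)C(C)C)c(OC)c(OC)c1C(=O)C#Cc1cc(CC=C(C)C)c(O[Si](C)(C)C(C)(C)C)c(CC=C(C)C)c1
F13 | step 12 | 2-[4-(tert-butyldimethylsilyloxy)-3,5-bis(3-methylbut-2-en-1-yl)phenyl]-3,5-dihydroxy-6-methoxy-7-(triisopropylsilyloxy)-4H-chromen-4-one | COc1c(O[Si](C(C)C)(C(C)C)C(C)C)cc2oc(-c3cc(CC=C(C)C)c(O[Si](C)(C)C(C)(C)C)c(CC=C(C)C)c3)c(O)c(=O)c2c1O
A1 | alternative 1 | 2-[4-hydroxy-3,5-bis(3-methylbut-2-en-1-yl)phenyl]-3,6-dimethoxy-5,7-bis(methoxymethoxy)-4H-chromen-4-one | COc1c(OCOC)cc2oc(-c3cc(CC=C(C)C)c(O)c(CC=C(C)C)c3)c(OC)c(=O)c2c1OCOC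
A2 | alternative 1 | 2-[4-hydroxy-3,5-bis(hydroxymethyl)phenyl]-3,6-dimethoxy-5,7-bis(methoxymethoxy)-4H-chromen-4-one | COc1c(OCOC)cc2oc(-c3cc(CO)c(O)c(CO)c3)c(OC)c(=O)c2c1OCOC
A3 | alternative 1 | 2-methylprop-1-en-1-ylboronic acid | CC(C)=CB(O)O
A4 | alternative 2 | 2-[4-(allyloxy)-3,5-bis(3-methylbut-2-en-1-yl)phenyl]-5,7-dihydroxy-3,6-dimethoxy-4H-chromen-4-one | COc1c(O)cc2oc(-c3cc(CC=C(C)C)c(OCC=C)c(CC=C(C)C)c3)c(OC)c(=O)c2c1O
A5 | alternative 2 | methyl 4-{6-[4-(allyloxy)-3,5-bis(3-methylbut-2-en-1-yl)phenyl]-5-methoxy-4-oxo-4H-pyran-2-yl}-2-methoxy-3-oxobutanoate (racemic) | COC(=O)C(OC)C(=O)Cc1cc(=O)c(OC)c(-c2cc(CC=C(C)C)c(OCC=C)c(CC=C(C)C)c2)o1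
A6 | alternative 3 | 2-[3,5-dibromo-4-(methoxymethoxy)phenyl]-3,6-dimethoxy-5,7-bis(methoxymethoxy)-4H-chromen-4-one | COc1c(OCOC)cc2oc(-c3cc(Br)c(OCOC)c(Br)c3)c(OC)c(=O)c2c1OCOC
A7 | alternative 3 | tert-butyl({2-[3,5-dibromo-4-(methoxymethoxy)phenyl]-5-methoxy-4,6-bis(methoxymethoxy)-1-benzofuran-3-yl}oxy)dimethylsilane | COc1c(OCOC)cc2oc(-c3cc(Br)c(OCOC)c(Br)c3)c(O[Si](C)(C)C(C)(C)C)c2c1OCOC
A8 | alternative 3 | 3-chloro-3-methoxy-3H-diazirine | COC1(Cl)N=N1
A9 | alternative 3 | chloro(methoxy)carbene | CO[C]Cl
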